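**Plan**
1. Retrosynthesis: the ester C–O bond is cut first, then O1–C2 of the oxolane (benzylic cation closure), then the two C–C bonds that flank C3–C4, namely C3–C2 (aldol) and C4–CH2Ar (conjugate addition).
2. Enabling feature: in the oxolane (O1, C2, C3, C4, C5), C3 and C4 each carry one aryl-bearing carbon (C2 and the benzylic CH2), both derived from O-benzylvanillin, and the chain CH2O–C3–C4–C5 is the four-carbon skeleton of a butenolide (carbonyl, alpha, beta and acetal carbon).
3. Forward: the menthyloxy butenolide and the aldehyde thioacetal are made, the three components are joined in one flask without ring closure, LiAlH4 opens the lactone and releases the auxiliary, sulfur is removed, and the only ring closes last at O1–C2; acylation and debenzylation finish.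
4. Stereochemistry: the (5S) acetal carbon (from (+)-menthol, by crystallisation) directs the anion anti and sets C4; C4 directs the aldol anti and sets C3. The trans lactone becomes the 3,4-cis oxolane because the ring at C3 then runs through C2 instead of the former carbonyl carbon. C2 is set 2,3-trans in the cation closure, and the ester stereocentre comes from (R)-2-methylbutanoic acid.

Key step: step 4

Assumption: the carbinol carbon formed in step 4 is expected as a mixture of epimers. Compounds 10, 11 and 12 are drawn and named as the (R)-carbinol epimer and both epimers are carried on together, since step 7 passes through the planar benzylic cation.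

Step 1
Reactants: 1 furfural
Product: 3 5-hydroxyfuran-2(5H)-one (racemic), via furfural endoperoxide 2 (not isolated)
Conditions: O2, methylene blue (cat.), MeOH, visible light, 20 °C
Reagents that add atoms: oxygen, O=O
Why: Singlet-oxygen [4+2] cycloaddition to the furan gives endoperoxide 2, which methanol cleaves with loss of the formyl carbon as methyl formate (dye-sensitised photooxygenation of furfural); the hemiacetal carbon of 3 is racemic and labile.

Step 2
Reactants: 3 5-hydroxyfuran-2(5H)-one; 4 (+)-menthol
Product: 5 (5S)-5-(d-menthyloxy)furan-2(5H)-one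
Conditions: camphorsulfonic acid (cat.), toluene, reflux, azeotropic removal of water; crystallisation from hexane, mother liquor re-equilibrated with the same acid
Reagents that add atoms: none
Why: Acid-catalysed acetalisation through the cyclic oxocarbenium ion should give both C5 epimers, and since C5 epimerises under the same acid the less soluble (5S) d-menthyl epimer can be collected by crystallisation, so C5 is set by crystallisation-driven resolution against the menthyl group.

Step 3
Reactants: 6 4-benzyloxy-3-methoxybenzaldehyde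
Product: 7 1-benzyloxy-4-[bis(phenylthio)methyl]-2-methoxybenzene
Conditions: PhSH (2.1 equiv), BF3·OEt2 (0.1 equiv), CH2Cl2, 0 °C
Reagents that add atoms: thiophenol, Sc1ccccc1
Why: Lewis-acid-catalysed dithioacetalisation of an aromatic aldehyde is fast at 0 °C and should outrun any attack on the aryl benzyl ether when BF3·OEt2 is used only catalytically; no stereocentre is formed.

Step 4
Reactants: 7 1-benzyloxy-4-[bis(phenylthio)methyl]-2-methoxybenzene; 5 (5S)-5-(d-menthyloxy)furan-2(5H)-one; 6 4-benzyloxy-3-methoxybenzaldehyde
Product: 10 (3R,4S,5S)-3-[(R)-(4-benzyloxy-3-methoxyphenyl)(hydroxy)methyl]-4-[(4-benzyloxy-3-methoxyphenyl)bis(phenylthio)methyl]-5-(d-menthyloxy)oxolan-2-one, via lithiated thioacetal 8 (not isolated), via lactone lithium enolate 9 (not isolated)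
Conditions: n-BuLi, THF, −78 °C; then 5, −78 °C; then 6, −78 °C; AcOH quench at −78 °C
Reagents that add atoms: none
Why: n-BuLi removes the acetal proton of 7 to give the soft, doubly sulfur-stabilised benzylic anion 8, which adds 1,4 to butenolide 5 and forms the C4–C(SPh)2Ar bond; the lithium enolate 9 then adds to the carbonyl of 6 in an aldol reaction and forms the C3–carbinol bond, so no ring is closed. The closest known reaction type is the tandem Michael addition–aldol trapping of lithiated aryl dithioacetals on 5-alkoxybutenolides. The anion should enter on the face of the planar butenolide opposite the C5 menthyloxy group, which sets C4 as S. The enolate should be attacked on the face opposite the very large bis(phenylthio)benzyl group at C4, which sets C3 as R and makes the lactone trans,trans. The carbinol carbon is only weakly controlled by the aldol transition state, which is tolerated because step 7 ionises it. The step needs 1,4- over 1,2-addition and kinetic trapping without retro-aldol or retro-Michael reaction, which the soft anion, the constant −78 °C and the cold acetic acid quench should secure.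

Step 5
Reactants: 10 the aldol adduct
Product: 11 (2S,3S)-2-[(R)-(4-benzyloxy-3-methoxyphenyl)(hydroxy)methyl]-3-[(4-benzyloxy-3-methoxyphenyl)bis(phenylthio)methyl]butane-1,4-diol
Conditions: LiAlH4, THF, 0 °C to rt; aqueous NaOH work-up
Reagents that add atoms: none
Why: Hydride reduction of the lactone opens the ring to a hemiacetal alkoxide at the former acetal carbon, which expels mentholate to an aldehyde that is reduced in turn, so the acylal-type lactone becomes the 1,4-diol and the auxiliary leaves in the same operation while thioacetal, benzyl ethers and the stereocentres stay untouched.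

Step 6
Reactants: 11 the bis(phenylthio) triol
Product: 12 (2S,3S)-2-[(R)-(4-benzyloxy-3-methoxyphenyl)(hydroxy)methyl]-3-(4-benzyloxy-3-methoxybenzyl)butane-1,4-diol
Conditions: NiCl2·6H2O, NaBH4, MeOH/THF, 0 °C
Reagents that add atoms: none
Why: Ni2B formed in the flask should hydrogenolyse both benzylic C–S bonds (reductive desulfurisation of a dithioacetal to CH2) under conditions that leave aryl benzyl ethers and the benzylic alcohol intact; no stereocentre is affected.

Step 7
Reactants: 12 the desulfurised triol
Product: 13 [(2R,3S,4S)-2-(4-benzyloxy-3-methoxyphenyl)-4-(4-benzyloxy-3-methoxybenzyl)oxolan-3-yl]methanol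
Conditions: camphorsulfonic acid (0.1 equiv), CH2Cl2, 0 °C; Et3N quench
Reagents that add atoms: none
Why: Acid ionises the para-alkoxybenzylic alcohol of either epimer to a stabilised cation that is captured by the hydroxymethyl group on C4 in an SN1 cycloetherification (the other primary alcohol could only give an oxetane), and C2 should be set as R because the aryl group takes the position trans to the C3 hydroxymethyl group in a closure that is reversible under the acid.

Step 8
Reactants: 13 the oxolane alcohol; 14 (R)-2-methylbutanoic acid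
Product: 15 [(2R,3S,4S)-2-(4-benzyloxy-3-methoxyphenyl)-4-(4-benzyloxy-3-methoxybenzyl)oxolan-3-yl]methyl (2R)-2-methylbutanoate
Conditions: DCC, DMAP (cat.), CH2Cl2, 0 °C to rt
Reagents that add atoms: none
Why: Steglich esterification of the single remaining primary alcohol; the alpha stereocentre of this simple alpha-alkyl acid is not expected to epimerise at 0 °C with catalytic DMAP.

Step 9
Reactants: 15 the dibenzyl ester
Product: 16 [(2R,3S,4S)-2-(4-hydroxy-3-methoxyphenyl)-4-(4-hydroxy-3-methoxybenzyl)oxolan-3-yl]methyl (2R)-2-methylbutanoate (target)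
Conditions: H2 (1 atm), 10% Pd/C, EtOAc, rt, stopped after uptake of two equivalents
Reagents that add atoms: none
Why: Hydrogenolysis of aryl benzyl ethers over Pd/C is much faster than cleavage of the cyclic benzylic C2–O1 bond in a neutral aprotic solvent at one atmosphere, so both phenols should be freed while the oxolane, the ester and all four stereocentres remain.

**Compound list**
1 | furfural (furan-2-carbaldehyde) | O=Cc1ccco1 | starting material
2 | furfural endoperoxide, 2,3,7-trioxabicyclo[2.2.1]hept-5-ene-1-carbaldehyde (racemic, not isolated) | O=CC12C=CC(OO1)O2 | intermediate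
3 | 5-hydroxyfuran-2(5H)-one (racemic) | OC1OC(=O)C=C1 | intermediate
4 | (+)-menthol, (1S,2R,5S)-2-isopropyl-5-methylcyclohexan-1-ol | CC(C)[C@H]1CC[C@H](C)C[C@@H]1O | starting material
5 | (5S)-5-(d-menthyloxy)furan-2(5H)-one, d-menthyl = (1S,2R,5S)-2-isopropyl-5-methylcyclohexyl | O=C1O[C@H](O[C@H]2C[C@@H](C)CC[C@@H]2C(C)C)C=C1 | intermediate
6 | 4-benzyloxy-3-methoxybenzaldehyde | COc1cc(C=O)ccc1OCc1ccccc1 | starting material
7 | 1-benzyloxy-4-[bis(phenylthio)methyl]-2-methoxybenzene | COc1cc(C(Sc2ccccc2)Sc2ccccc2)ccc1OCc1ccccc1 | intermediate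
8 | [(4-benzyloxy-3-methoxyphenyl)bis(phenylthio)methyl]lithium (not isolated) | [Li]C(Sc1ccccc1)(Sc1ccccc1)c1ccc(OCc2ccccc2)c(OC)c1 | intermediate
9 | O-lithium enolate of (4S,5S)-4-[(4-benzyloxy-3-methoxyphenyl)bis(phenylthio)methyl]-5-(d-menthyloxy)oxolan-2-one (not isolated) | [Li]OC1=C[C@H](C(Sc2ccccc2)(Sc2ccccc2)c2ccc(OCc3ccccc3)c(OC)c2)[C@@H](O[C@H]2C[C@@H](C)CC[C@@H]2C(C)C)O1 | intermediate
10 | (3R,4S,5S)-3-[(R)-(4-benzyloxy-3-methoxyphenyl)(hydroxy)methyl]-4-[(4-benzyloxy-3-methoxyphenyl)bis(phenylthio)methyl]-5-(d-menthyloxy)oxolan-2-one | O=C1O[C@H](O[C@H]2C[C@@H](C)CC[C@@H]2C(C)C)[C@@H](C(Sc2ccccc2)(Sc2ccccc2)c2ccc(OCc3ccccc3)c(OC)c2)[C@@H]1[C@@H](O)c1ccc(OCc2ccccc2)c(OC)c1 | intermediate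
11 | (2S,3S)-2-[(R)-(4-benzyloxy-3-methoxyphenyl)(hydroxy)methyl]-3-[(4-benzyloxy-3-methoxyphenyl)bis(phenylthio)methyl]butane-1,4-diol | OC[C@H]([C@H](C(Sc1ccccc1)(Sc1ccccc1)c1ccc(OCc2ccccc2)c(OC)c1)CO)[C@@H](O)c1ccc(OCc2ccccc2)c(OC)c1 | intermediate
12 | (2S,3S)-2-[(R)-(4-benzyloxy-3-methoxyphenyl)(hydroxy)methyl]-3-(4-benzyloxy-3-methoxybenzyl)butane-1,4-diol | OC[C@H]([C@H](Cc1ccc(OCc2ccccc2)c(OC)c1)CO)[C@@H](O)c1ccc(OCc2ccccc2)c(OC)c1 | intermediate
13 | [(2R,3S,4S)-2-(4-benzyloxy-3-methoxyphenyl)-4-(4-benzyloxy-3-methoxybenzyl)oxolan-3-yl]methanol | OC[C@@H]1[C@H](Cc2ccc(OCc3ccccc3)c(OC)c2)CO[C@H]1c1ccc(OCc2ccccc2)c(OC)c1 | intermediate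
14 | (R)-2-methylbutanoic acid | CC[C@@H](C)C(=O)O | starting material
15 | [(2R,3S,4S)-2-(4-benzyloxy-3-methoxyphenyl)-4-(4-benzyloxy-3-methoxybenzyl)oxolan-3-yl]methyl (2R)-2-methylbutanoate | CC[C@@H](C)C(=O)OC[C@@H]1[C@H](Cc2ccc(OCc3ccccc3)c(OC)c2)CO[C@H]1c1ccc(OCc2ccccc2)c(OC)c1 | intermediate
16 | [(2R,3S,4S)-2-(4-hydroxy-3-methoxyphenyl)-4-(4-hydroxy-3-methoxybenzyl)oxolan-3-yl]methyl (2R)-2-methylbutanoate (CNP0315069.1) | CC[C@@H](C)C(=O)OC[C@@H]1[C@H](Cc2ccc(O)c(OC)c2)CO[C@H]1c1ccc(O)c(OC)c1 | target

**Step count**
Total steps: 9. Longest linear sequence: 8 steps (1, 2, 4, 5, 6, 7, 8, 9 from furfural); the thioacetal branch (step 3) joins at step 4.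

**Steps most likely to fail**

Step 4. The lithium aldolate may revert by retro-aldol or retro-Michael reaction, the anion may add 1,2 to the lactone carbonyl, or proton transfer may leave the enolate untrapped. Fallback: the coupling is split into two operations. It sets out from 7 and 5: anion 8 is added to 5 as before, but enolate 9 is quenched with AcOH at −78 °C and the conjugate adduct (4S,5S)-4-[(4-benzyloxy-3-methoxyphenyl)bis(phenylthio)methyl]-5-(d-menthyloxy)oxolan-2-one F1 is isolated. F1 is then deprotonated with LiN(iPr)2 in THF at −78 °C, the enolate is transmetalated with ZnCl2 (a zinc aldolate is less prone to retro-aldol cleavage) and 6 is added. This comes back to the route at 10.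

Step 7. The benzylic cation may be intercepted by the electron-rich pendant arene (Friedel–Crafts closure to an aryltetralin), or the product may re-ionise and drift the same way on prolonged acid contact. Fallback: the closure is moved to the free-phenol level, where ionisation needs far weaker acid. It sets out from 12: the aryl benzyl ethers are hydrogenolysed (H2, 10% Pd/C, EtOAc, rt, neutral; no cyclic benzylic ether is present yet) to (2S,3S)-2-[(R)-hydroxy(4-hydroxy-3-methoxyphenyl)methyl]-3-(4-hydroxy-3-methoxybenzyl)butane-1,4-diol F2. The ring is closed through the para-quinone methide with pyridinium p-toluenesulfonate (cat.) in MeCN at rt to (−)-lariciresinol, [(2R,3S,4S)-2-(4-hydroxy-3-methoxyphenyl)-4-(4-hydroxy-3-methoxybenzyl)oxolan-3-yl]methanol F3. Only the phenols are then re-benzylated (BnBr, K2CO3, acetone, reflux), which comes back to the route at 13.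

Step 6. C–S hydrogenolysis at the hindered, fully substituted benzylic carbon may stall at the mono(phenylthio) stage, or the polar triol may be held on the nickel surface. Fallback: sulfur is removed earlier and by a radical chain instead of a metal surface. It sets out from 10: Bu3SnH (excess) and AIBN (cat.) in toluene at reflux should give (3R,4S,5S)-4-(4-benzyloxy-3-methoxybenzyl)-3-[(R)-(4-benzyloxy-3-methoxyphenyl)(hydroxy)methyl]-5-(d-menthyloxy)oxolan-2-one F4. Reduction of F4 with LiAlH4 in THF at 0 °C then opens the lactone and releases the auxiliary, which comes back to the route at 12.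

**Further compounds**
F1 | step 4 | (4S,5S)-4-[(4-benzyloxy-3-methoxyphenyl)bis(phenylthio)methyl]-5-(d-menthyloxy)oxolan-2-one | O=C1C[C@H](C(Sc2ccccc2)(Sc2ccccc2)c2ccc(OCc3ccccc3)c(OC)c2)[C@@H](O[C@H]2C[C@@H](C)CC[C@@H]2C(C)C)O1
F2 | step 7 | (2S,3S)-2-[(R)-hydroxy(4-hydroxy-3-methoxyphenyl)methyl]-3-(4-hydroxy-3-methoxybenzyl)butane-1,4-diol | OC[C@H]([C@H](Cc1ccc(O)c(OC)c1)CO)[C@@H](O)c1ccc(O)c(OC)c1
F3 | step 7 | (−)-lariciresinol, [(2R,3S,4S)-2-(4-hydroxy-3-methoxyphenyl)-4-(4-hydroxy-3-methoxybenzyl)oxolan-3-yl]methanol | OC[C@@H]1[C@H](Cc2ccc(O)c(OC)c2)CO[C@H]1c1ccc(O)c(OC)c1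
F4 | step 6 | (3R,4S,5S)-4-(4-benzyloxy-3-methoxybenzyl)-3-[(R)-(4-benzyloxy-3-methoxyphenyl)(hydroxy)methyl]-5-(d-menthyloxy)oxolan-2-one | O=C1O[C@H](O[C@H]2C[C@@H](C)CC[C@@H]2C(C)C)[C@@H](Cc2ccc(OCc3ccccc3)c(OC)c2)[C@@H]1[C@@H](O)c1ccc(OCc2ccccc2)c(OC)c1
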